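**Plan**

1. Atoms are numbered as in 1-benzoxepin (O1, C2–C5, C5a, C6–C9, C9a). The retrosynthesis cuts the C2–CH2Br arm back to a lactone carbonyl, ring B at C3=C4 (ring-closing metathesis) and at the O1–C2 acyl bond, and ring A at C6–C7 and C8–C9.
2. Enabling feature: C7 carries bromine next to quaternary C6 and is linked through C8–C9 to the oxygen-bearing quaternary C9a. C7–Br is therefore treated as a latent C7–B bond: a B-vinyl group (C7=C8) is inserted between the boron-bound tertiary carbon C6 and the CH2 (C9) of a 2,2-disubstituted epoxide whose oxygen stays on C9a.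
3. Forward order: acyclic chain (conjugate borylation, auxiliary-controlled allylation, methyl ketone, epoxide), then ring A by the borate annulation, then C7–B to C7–Br, then ring B by acylation and metathesis, then the C2 arm.
4. Stereochemistry: C5a from an Evans alkylation; C9a from Felkin–Anh epoxide formation next to C5a; C7 from the annulation (boron cis to the C9a oxygen) followed by bromination with inversion; C2 from hydroboration anti to the axial C9a methyl.

Key step: step 7

**Route**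

Step 1
Reactants: 1 (4S)-4-benzyl-1,3-oxazolidin-2-one; 2 3-methylbut-2-enoyl chloride
Product: 3 (4S)-4-benzyl-3-(3-methylbut-2-enoyl)-1,3-oxazolidin-2-one
Conditions: n-BuLi, THF, −78 °C; then 2, −78 → 0 °C
Reagents that add atoms: none
Why: N-acylation of the lithiated oxazolidinone by the acid chloride (standard auxiliary loading); no stereocentre is formed.

Step 2
Reactants: 3 (4S)-4-benzyl-3-(3-methylbut-2-enoyl)-1,3-oxazolidin-2-one
Product: 4 (4S)-4-benzyl-3-[3-methyl-3-(4,4,5,5-tetramethyl-1,3,2-dioxaborolan-2-yl)butanoyl]-1,3-oxazolidin-2-one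
Conditions: B2pin2, CuCl (5 mol %), DPEphos (5 mol %), NaOt-Bu (10 mol %), i-PrOH (2 equiv), THF, rt
Reagents that add atoms: bis(pinacolato)diboron, CC1(C)OB(OC1(C)C)B1OC(C)(C)C(C)(C)O1
Why: Copper-catalysed conjugate borylation of the β,β-disubstituted enoyl imide should place boron on the tertiary carbon that becomes C6, which is not stereogenic; the hindered alcohol is chosen to limit alcoholysis of the imide.

Step 3
Reactants: 4 (4S)-4-benzyl-3-[3-methyl-3-(4,4,5,5-tetramethyl-1,3,2-dioxaborolan-2-yl)butanoyl]-1,3-oxazolidin-2-one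
Product: 5 (4S)-4-benzyl-3-{(2S)-2-[2-(4,4,5,5-tetramethyl-1,3,2-dioxaborolan-2-yl)propan-2-yl]pent-4-enoyl}-1,3-oxazolidin-2-one
Conditions: NaN(SiMe3)2, THF, −78 °C; allyl iodide, −78 → −40 °C
Reagents that add atoms: allyl iodide, C=CCI
Why: Evans alkylation, in which the chelated Z-sodium enolate should be allylated on the face away from the benzyl group, setting the future C5a centre (2S).

Step 4
Reactants: 5 (4S)-4-benzyl-3-{(2S)-2-[2-(4,4,5,5-tetramethyl-1,3,2-dioxaborolan-2-yl)propan-2-yl]pent-4-enoyl}-1,3-oxazolidin-2-one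
Product: 6 S-ethyl (2S)-2-[2-(4,4,5,5-tetramethyl-1,3,2-dioxaborolan-2-yl)propan-2-yl]pent-4-enethioate
Conditions: EtSH, n-BuLi, THF, 0 °C → rt
Reagents that add atoms: ethanethiol, CCS
Why: Thiolate cleavage of the hindered imide at the exocyclic carbonyl (transthioesterification) should release the auxiliary without the peroxide that would oxidise the C–B bond and without epimerising the α-centre.

Step 5
Reactants: 6 S-ethyl (2S)-2-[2-(4,4,5,5-tetramethyl-1,3,2-dioxaborolan-2-yl)propan-2-yl]pent-4-enethioate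
Product: 7 (3S)-3-[2-(4,4,5,5-tetramethyl-1,3,2-dioxaborolan-2-yl)propan-2-yl]hex-5-en-2-one
Conditions: Me2CuLi (from CuI and MeLi), Et2O, −78 → −30 °C
Reagents that add atoms: lithium dimethylcuprate, [Li+].C[Cu-]C
Why: Cuprate acylation of a thioester should stop at the methyl ketone and is not basic enough to epimerise the α-stereocentre.

Step 6
Reactants: 7 (3S)-3-[2-(4,4,5,5-tetramethyl-1,3,2-dioxaborolan-2-yl)propan-2-yl]hex-5-en-2-one
Product: 8 4,4,5,5-tetramethyl-2-{(3S)-2-methyl-3-[(2R)-2-methyloxiran-2-yl]hex-5-en-2-yl}-1,3,2-dioxaborolane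
Conditions: Me3S+ I−, n-BuLi, THF, −10 °C; then 7, −78 → 0 °C
Reagents that add atoms: trimethylsulfonium iodide, C[S+](C)C.[I-]
Why: Corey–Chaykovsky methylene transfer, in which irreversible Felkin–Anh addition of the ylide anti to the bulky boron-bearing tert-alkyl group should set the epoxide carbon (future C9a) as R.

Step 7
Reactants: 8 4,4,5,5-tetramethyl-2-{(3S)-2-methyl-3-[(2R)-2-methyloxiran-2-yl]hex-5-en-2-yl}-1,3,2-dioxaborolane
Product: 11 triethyl{[(1S,2S,4R)-1,3,3-trimethyl-2-(prop-2-en-1-yl)-4-(4,4,5,5-tetramethyl-1,3,2-dioxaborolan-2-yl)cyclohexyl]oxy}silane, via lithium vinylborate complex 9 (not isolated), via lithium alkoxide 10 (not isolated)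
Conditions: CH2=CHLi (from (CH2=CH)4Sn and n-BuLi), Et2O, −78 → 0 °C; toluene, 60 °C; then Et3SiOTf, −78 → 0 °C
Reagents that add atoms: vinyllithium, [Li]C=C; triethylsilyl trifluoromethanesulfonate, CC[Si](CC)(CC)OS(=O)(=O)C(F)(F)F
Why: Proposed new method: vinyllithium should add to boron faster than to the epoxide and give ate complex 9, in which C8 (the β-carbon of the B-vinyl group) is an anionic π-nucleophile held six atoms from the epoxide CH2 (C9) while the lithium ion on the pinacolate oxygens can activate the epoxide oxygen; attack of C8 on C9 opens the epoxide with SN2 geometry and, as charge builds at C7, the tertiary carbon C6 shifts from boron to C7 (1,2-metallate rearrangement), so C8–C9 and C6–C7 form in one event. The closest known reaction type is the electrophile-induced 1,2-metallate rearrangement of vinylboron ate complexes (Zweifel olefination, three-component conjunctive couplings, opening of epoxides by lithium trialkylvinylborates), which has not been run with the electrophile tethered to the migrating carbon. Ring A closes through a chair-like six-membered transition state by endo opening of the epoxide at its unsubstituted carbon (7-endo-tet for the borate, contracting to the cyclohexane as C6 moves from B to C7); because C9 is tethered to C6, both bonds must form on the same face of the vinyl group, which a stepwise, charge-separated shift allows. C5a and C9a are carried over unchanged (the C9a–O bond is not broken), and the new centre C7 is expected to carry boron axial and cis to the C9a oxygen because the lithium ion bridges the pinacolate and epoxide oxygens in the transition state. The step needs attack at the CH2 and not at the quaternary epoxide carbon, which is secured by the absence of a strong Lewis acid so that only the SN2-accessible carbon reacts, and it needs carbon to migrate in preference to a pinacol oxygen, the usual order for such complexes. The lithium alkoxide 10 is silylated in the same flask so that the next step can use an aryllithium.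

Step 8
Reactants: 11 triethyl{[(1S,2S,4R)-1,3,3-trimethyl-2-(prop-2-en-1-yl)-4-(4,4,5,5-tetramethyl-1,3,2-dioxaborolan-2-yl)cyclohexyl]oxy}silane
Product: 14 (1S,2S,4S)-4-bromo-1,3,3-trimethyl-2-(prop-2-en-1-yl)cyclohexan-1-ol, via lithium arylborate complex 12 (not isolated), via bromo silyl ether 13 (not isolated)
Conditions: 3,5-(CF3)2C6H3Br, n-BuLi, THF, −78 °C; add 11, −78 °C; NBS, −78 °C → rt; then HCl (1 M), MeOH, rt
Reagents that add atoms: N-bromosuccinimide, O=C1CCC(=O)N1Br
Why: Stereoinvertive electrophilic bromination (SE2 with inversion) of the electron-poor aryl boronate complex should turn the axial C–B bond into the equatorial C7–Br bond, and acidic methanolysis then removes the silyl ether.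

Step 9
Reactants: 15 ethyl 2-(hydroxymethyl)prop-2-enoate
Product: 16 ethyl 2-({[tert-butyl(dimethyl)silyl]oxy}methyl)prop-2-enoate
Conditions: t-BuMe2SiCl, imidazole, DMF, rt
Reagents that add atoms: tert-butyldimethylsilyl chloride, CC(C)(C)[Si](C)(C)Cl
Why: Standard silylation of a primary allylic alcohol.

Step 10
Reactants: 16 ethyl 2-({[tert-butyl(dimethyl)silyl]oxy}methyl)prop-2-enoate
Product: 17 2-({[tert-butyl(dimethyl)silyl]oxy}methyl)prop-2-enoic acid
Conditions: LiOH·H2O, THF/H2O, 0 °C → rt; HCl to pH 3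
Reagents that add atoms: lithium hydroxide, [Li+].[OH-]
Why: Saponification of the ethyl ester, which the primary silyl ether should survive at this temperature.

Step 11
Reactants: 14 (1S,2S,4S)-4-bromo-1,3,3-trimethyl-2-(prop-2-en-1-yl)cyclohexan-1-ol; 17 2-({[tert-butyl(dimethyl)silyl]oxy}methyl)prop-2-enoic acid
Product: 20 (1S,2S,4S)-4-bromo-1,3,3-trimethyl-2-(prop-2-en-1-yl)cyclohexyl 2-({[tert-butyl(dimethyl)silyl]oxy}methyl)prop-2-enoate, via acid chloride 18 (not isolated), via lithium alkoxide 19 (not isolated)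
Conditions: 17, 1-chloro-N,N,2-trimethylprop-1-en-1-amine, CH2Cl2, 0 °C → rt; 14, LiN(SiMe3)2, THF, −78 °C; combine, −78 °C → rt
Reagents that add atoms: none
Why: Acylation of the hindered tertiary alkoxide by an acid chloride made under neutral conditions, the reliable way to esterify an equatorial tertiary alcohol of this kind.

Step 12
Reactants: 20 (1S,2S,4S)-4-bromo-1,3,3-trimethyl-2-(prop-2-en-1-yl)cyclohexyl 2-({[tert-butyl(dimethyl)silyl]oxy}methyl)prop-2-enoate
Product: 21 (5aS,7S,9aS)-7-bromo-3-({[tert-butyl(dimethyl)silyl]oxy}methyl)-6,6,9a-trimethyl-5a,6,7,8,9,9a-hexahydro-1-benzoxepin-2(5H)-one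
Conditions: second-generation Grubbs catalyst (H2IMes)(PCy3)Cl2Ru=CHPh (10 mol %), toluene (2 mM), 80 °C
Reagents that add atoms: none
Why: Ring-closing metathesis between the allyl group and the 2-substituted acrylate should close the seven-membered ring B with the C3=C4 alkene necessarily cis in the ring, the two reacting arms being gauche on the trans-diequatorial C5a/C9a positions.

Step 13
Reactants: 21 (5aS,7S,9aS)-7-bromo-3-({[tert-butyl(dimethyl)silyl]oxy}methyl)-6,6,9a-trimethyl-5a,6,7,8,9,9a-hexahydro-1-benzoxepin-2(5H)-one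
Product: 22 {[(5aS,7S,9aS)-7-bromo-6,6,9a-trimethyl-2-methylidene-2,5,5a,6,7,8,9,9a-octahydro-1-benzoxepin-3-yl]methoxy}(tert-butyl)dimethylsilane
Conditions: Cp2TiMe2, toluene, 70 °C, dark
Reagents that add atoms: dimethyltitanocene, C[Ti](C)(C1C=CC=C1)C1C=CC=C1
Why: Petasis methylenation converts the lactone carbonyl into the exocyclic enol ether under non-basic conditions that the alkyl bromide and silyl ether should tolerate.

Step 14
Reactants: 22 {[(5aS,7S,9aS)-7-bromo-6,6,9a-trimethyl-2-methylidene-2,5,5a,6,7,8,9,9a-octahydro-1-benzoxepin-3-yl]methoxy}(tert-butyl)dimethylsilane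
Product: 24 [(2R,5aS,7S,9aS)-7-bromo-3-({[tert-butyl(dimethyl)silyl]oxy}methyl)-6,6,9a-trimethyl-2,5,5a,6,7,8,9,9a-octahydro-1-benzoxepin-2-yl]methanol, via alkylborane 23 (not isolated)
Conditions: 9-BBN, THF, 0 °C → rt; then NaOH (3 M), H2O2 (30%), 0 °C
Reagents that add atoms: hydrogen peroxide, OO
Why: Hydroboration–oxidation of the exocyclic enol ether, in which the bulky borane should add to the terminal CH2 in preference to the trisubstituted alkene and deliver hydrogen to C2 from the face opposite the axial C9a methyl, setting C2 as R with the hydroxymethyl group cis to that methyl.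

Step 15
Reactants: 24 [(2R,5aS,7S,9aS)-7-bromo-3-({[tert-butyl(dimethyl)silyl]oxy}methyl)-6,6,9a-trimethyl-2,5,5a,6,7,8,9,9a-octahydro-1-benzoxepin-2-yl]methanol
Product: 25 {[(2R,5aS,7S,9aS)-7-bromo-2-(bromomethyl)-6,6,9a-trimethyl-2,5,5a,6,7,8,9,9a-octahydro-1-benzoxepin-3-yl]methoxy}(tert-butyl)dimethylsilane
Conditions: CBr4, PPh3, CH2Cl2, 0 °C
Reagents that add atoms: carbon tetrabromide, BrC(Br)(Br)Br
Why: Appel bromination of the primary alcohol, which does not touch the C2 stereocentre.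

Step 16
Reactants: 25 {[(2R,5aS,7S,9aS)-7-bromo-2-(bromomethyl)-6,6,9a-trimethyl-2,5,5a,6,7,8,9,9a-octahydro-1-benzoxepin-3-yl]methoxy}(tert-butyl)dimethylsilane
Product: 26 [(2R,5aS,7S,9aS)-7-bromo-2-(bromomethyl)-6,6,9a-trimethyl-2,5,5a,6,7,8,9,9a-octahydro-1-benzoxepin-3-yl]methanol
Conditions: HF·pyridine, THF, 0 °C → rt
Reagents that add atoms: none
Why: Fluoride cleavage of the primary silyl ether under buffered conditions that should leave both bromides and the allylic ether untouched.

**Compound list**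

1 | (4S)-4-benzyl-1,3-oxazolidin-2-one | O=C1N[C@@H](Cc2ccccc2)CO1 | starting material
2 | 3-methylbut-2-enoyl chloride | CC(C)=CC(Cl)=O | starting material
3 | (4S)-4-benzyl-3-(3-methylbut-2-enoyl)-1,3-oxazolidin-2-one | CC(C)=CC(=O)N1[C@@H](Cc2ccccc2)COC1=O | intermediate
4 | (4S)-4-benzyl-3-[3-methyl-3-(4,4,5,5-tetramethyl-1,3,2-dioxaborolan-2-yl)butanoyl]-1,3-oxazolidin-2-one | CC(C)(CC(=O)N1[C@@H](Cc2ccccc2)COC1=O)B1OC(C)(C)C(C)(C)O1 | intermediate
5 | (4S)-4-benzyl-3-{(2S)-2-[2-(4,4,5,5-tetramethyl-1,3,2-dioxaborolan-2-yl)propan-2-yl]pent-4-enoyl}-1,3-oxazolidin-2-one | C=CC[C@H](C(=O)N1[C@@H](Cc2ccccc2)COC1=O)C(C)(C)B1OC(C)(C)C(C)(C)O1 | intermediate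
6 | S-ethyl (2S)-2-[2-(4,4,5,5-tetramethyl-1,3,2-dioxaborolan-2-yl)propan-2-yl]pent-4-enethioate | C=CC[C@H](C(=O)SCC)C(C)(C)B1OC(C)(C)C(C)(C)O1 | intermediate
7 | (3S)-3-[2-(4,4,5,5-tetramethyl-1,3,2-dioxaborolan-2-yl)propan-2-yl]hex-5-en-2-one | C=CC[C@H](C(C)=O)C(C)(C)B1OC(C)(C)C(C)(C)O1 | intermediate
8 | 4,4,5,5-tetramethyl-2-{(3S)-2-methyl-3-[(2R)-2-methyloxiran-2-yl]hex-5-en-2-yl}-1,3,2-dioxaborolane | C=CC[C@H]([C@]1(C)CO1)C(C)(C)B1OC(C)(C)C(C)(C)O1 | intermediate
9 | lithium ethenyl{(3S)-2-methyl-3-[(2R)-2-methyloxiran-2-yl]hex-5-en-2-yl}(2,3-dimethylbutane-2,3-diolato)borate (not isolated) | C=CC[C@H]([C@]1(C)CO1)C(C)(C)[B-]1(C=C)OC(C)(C)C(C)(C)O1.[Li+] | intermediate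
10 | lithium (1S,2S,4R)-1,3,3-trimethyl-2-(prop-2-en-1-yl)-4-(4,4,5,5-tetramethyl-1,3,2-dioxaborolan-2-yl)cyclohexan-1-olate (not isolated) | CC1(C)[C@H](B2OC(C)(C)C(C)(C)O2)CC[C@](C)([O-])[C@H]1CC=C.[Li+] | intermediate
11 | triethyl{[(1S,2S,4R)-1,3,3-trimethyl-2-(prop-2-en-1-yl)-4-(4,4,5,5-tetramethyl-1,3,2-dioxaborolan-2-yl)cyclohexyl]oxy}silane | CC1(C)[C@H](B2OC(C)(C)C(C)(C)O2)CC[C@](C)(O[Si](CC)(CC)CC)[C@H]1CC=C | intermediate
12 | lithium [3,5-bis(trifluoromethyl)phenyl](2,3-dimethylbutane-2,3-diolato){(1R,3S,4S)-2,2,4-trimethyl-3-(prop-2-en-1-yl)-4-[(triethylsilyl)oxy]cyclohexyl}borate (not isolated) | CC1(C)[C@H]([B-]2(c3cc(cc(c3)C(F)(F)F)C(F)(F)F)OC(C)(C)C(C)(C)O2)CC[C@](C)(O[Si](CC)(CC)CC)[C@H]1CC=C.[Li+] | intermediate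
13 | {[(1S,2S,4S)-4-bromo-1,3,3-trimethyl-2-(prop-2-en-1-yl)cyclohexyl]oxy}triethylsilane (not isolated) | CC1(C)[C@@H](Br)CC[C@](C)(O[Si](CC)(CC)CC)[C@H]1CC=C | intermediate
14 | (1S,2S,4S)-4-bromo-1,3,3-trimethyl-2-(prop-2-en-1-yl)cyclohexan-1-ol | CC1(C)[C@@H](Br)CC[C@](C)(O)[C@H]1CC=C | intermediate
15 | ethyl 2-(hydroxymethyl)prop-2-enoate | C=C(CO)C(=O)OCC | starting material
16 | ethyl 2-({[tert-butyl(dimethyl)silyl]oxy}methyl)prop-2-enoate | C=C(CO[Si](C)(C)C(C)(C)C)C(=O)OCC | intermediate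
17 | 2-({[tert-butyl(dimethyl)silyl]oxy}methyl)prop-2-enoic acid | C=C(CO[Si](C)(C)C(C)(C)C)C(=O)O | intermediate
18 | 2-({[tert-butyl(dimethyl)silyl]oxy}methyl)prop-2-enoyl chloride (not isolated) | C=C(CO[Si](C)(C)C(C)(C)C)C(=O)Cl | intermediate
19 | lithium (1S,2S,4S)-4-bromo-1,3,3-trimethyl-2-(prop-2-en-1-yl)cyclohexan-1-olate (not isolated) | CC1(C)[C@@H](Br)CC[C@](C)([O-])[C@H]1CC=C.[Li+] | intermediate
20 | (1S,2S,4S)-4-bromo-1,3,3-trimethyl-2-(prop-2-en-1-yl)cyclohexyl 2-({[tert-butyl(dimethyl)silyl]oxy}methyl)prop-2-enoate | CC1(C)[C@@H](Br)CC[C@](C)(OC(=O)C(=C)CO[Si](C)(C)C(C)(C)C)[C@H]1CC=C | intermediate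
21 | (5aS,7S,9aS)-7-bromo-3-({[tert-butyl(dimethyl)silyl]oxy}methyl)-6,6,9a-trimethyl-5a,6,7,8,9,9a-hexahydro-1-benzoxepin-2(5H)-one | CC1(C)[C@@H](Br)CC[C@]2(C)OC(=O)C(CO[Si](C)(C)C(C)(C)C)=CC[C@@H]12 | intermediate
22 | {[(5aS,7S,9aS)-7-bromo-6,6,9a-trimethyl-2-methylidene-2,5,5a,6,7,8,9,9a-octahydro-1-benzoxepin-3-yl]methoxy}(tert-butyl)dimethylsilane | CC1(C)[C@@H](Br)CC[C@]2(C)OC(=C)C(CO[Si](C)(C)C(C)(C)C)=CC[C@@H]12 | intermediate
23 | 9-{[(2S,5aS,7S,9aS)-7-bromo-3-({[tert-butyl(dimethyl)silyl]oxy}methyl)-6,6,9a-trimethyl-2,5,5a,6,7,8,9,9a-octahydro-1-benzoxepin-2-yl]methyl}-9-borabicyclo[3.3.1]nonane (not isolated) | CC1(C)[C@@H](Br)CC[C@]2(C)O[C@@H](CB3C4CCCC3CCC4)C(CO[Si](C)(C)C(C)(C)C)=CC[C@@H]12 | intermediate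
24 | [(2R,5aS,7S,9aS)-7-bromo-3-({[tert-butyl(dimethyl)silyl]oxy}methyl)-6,6,9a-trimethyl-2,5,5a,6,7,8,9,9a-octahydro-1-benzoxepin-2-yl]methanol | CC1(C)[C@@H](Br)CC[C@]2(C)O[C@@H](CO)C(CO[Si](C)(C)C(C)(C)C)=CC[C@@H]12 | intermediate
25 | {[(2R,5aS,7S,9aS)-7-bromo-2-(bromomethyl)-6,6,9a-trimethyl-2,5,5a,6,7,8,9,9a-octahydro-1-benzoxepin-3-yl]methoxy}(tert-butyl)dimethylsilane | CC1(C)[C@@H](Br)CC[C@]2(C)O[C@@H](CBr)C(CO[Si](C)(C)C(C)(C)C)=CC[C@@H]12 | intermediate
26 | [(2R,5aS,7S,9aS)-7-bromo-2-(bromomethyl)-6,6,9a-trimethyl-2,5,5a,6,7,8,9,9a-octahydro-1-benzoxepin-3-yl]methanol | CC1(C)[C@@H](Br)CC[C@]2(C)O[C@@H](CBr)C(CO)=CC[C@@H]12 | target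

**Step count**

Total steps: 16. Longest linear sequence: 14 (steps 1–8 and 11–16; steps 9 and 10 make the acid fragment).

**Steps most likely to fail**

Step 7 (Proposed new method). The borate π-bond may be too weak a nucleophile for the lithium-activated epoxide. If a stronger Lewis acid has to be added, ionisation at the quaternary epoxide carbon may divert the closure to a five-membered ring. The C7 centre may also form with boron equatorial, which the next step cannot use. The fallback uses known chemistry and forms the two ring bonds in separate steps; it sets out from 8 and comes back at 14. A Zweifel-type coupling of 8 with 1-ethoxyvinyllithium (ethyl vinyl ether, t-BuLi; then I2, NaOMe) forms the C6–C7 bond and should give the enol ether (2R)-2-[(4S)-2-ethoxy-3,3-dimethylhepta-1,6-dien-4-yl]-2-methyloxirane F1. Mild hydrolysis (oxalic acid on wet silica) should give the methyl ketone (4S)-3,3-dimethyl-4-[(2R)-2-methyloxiran-2-yl]hept-6-en-2-one F2. LiN(i-Pr)2 at −78 °C forms the kinetic methyl enolate, which on warming should open the epoxide at its CH2 (C8–C9 bond) to give the hydroxy ketone (3S,4S)-4-hydroxy-2,2,4-trimethyl-3-(prop-2-en-1-yl)cyclohexan-1-one F3. LiBH(s-Bu)3 should reduce the hindered C7 ketone from the equatorial side to the axial alcohol (1S,2S,4R)-1,3,3-trimethyl-2-(prop-2-en-1-yl)cyclohexane-1,4-diol F4. CBr4/PPh3 then replaces the secondary hydroxyl with inversion to reach 14.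

Step 8. Addition of the aryllithium to the axial boronate next to the quaternary carbon may be slow or incomplete, and single-electron pathways in the bromination may erode the inversion. The fallback sets out from 11 and comes back at 13. Oxidation of the C–B bond with NaBO3·4H2O (retention) should give the axial alcohol (1R,3S,4S)-2,2,4-trimethyl-3-(prop-2-en-1-yl)-4-[(triethylsilyl)oxy]cyclohexan-1-ol F5. CBr4/PPh3 then displaces the hydroxyl with inversion to give 13, which is carried through the acidic methanolysis of step 8.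

Step 14. Facial selectivity of the hydroboration at C2 may be poor, and the acid-labile dienyl enol ether 22 may undergo hydrolytic ring opening before it reacts. The fallback sets out from 21 and comes back at 25, so steps 13–15 are not needed. Bromomethyllithium (CH2Br2, MeLi·LiBr, THF, −78 °C) is added to the lactone carbonyl and should give the hemiketal (5aS,7S,9aS)-7-bromo-2-(bromomethyl)-3-({[tert-butyl(dimethyl)silyl]oxy}methyl)-6,6,9a-trimethyl-2,5,5a,6,7,8,9,9a-octahydro-1-benzoxepin-2-ol F6. Et3SiH with BF3·OEt2 at −78 °C should then reduce the derived oxocarbenium ion from the face opposite the axial C9a methyl to give 25.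

Further compounds
F1 | step 7 | (2R)-2-[(4S)-2-ethoxy-3,3-dimethylhepta-1,6-dien-4-yl]-2-methyloxirane | C=CC[C@H]([C@]1(C)CO1)C(C)(C)C(=C)OCC
F2 | step 7 | (4S)-3,3-dimethyl-4-[(2R)-2-methyloxiran-2-yl]hept-6-en-2-one | C=CC[C@H]([C@]1(C)CO1)C(C)(C)C(C)=O
F3 | step 7 | (3S,4S)-4-hydroxy-2,2,4-trimethyl-3-(prop-2-en-1-yl)cyclohexan-1-one | CC1(C)C(=O)CC[C@](C)(O)[C@H]1CC=C
F4 | step 7 | (1S,2S,4R)-1,3,3-trimethyl-2-(prop-2-en-1-yl)cyclohexane-1,4-diol | CC1(C)[C@H](O)CC[C@](C)(O)[C@H]1CC=C
F5 | step 8 | (1R,3S,4S)-2,2,4-trimethyl-3-(prop-2-en-1-yl)-4-[(triethylsilyl)oxy]cyclohexan-1-ol | CC1(C)[C@H](O)CC[C@](C)(O[Si](CC)(CC)CC)[C@H]1CC=C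
F6 | step 14 | (5aS,7S,9aS)-7-bromo-2-(bromomethyl)-3-({[tert-butyl(dimethyl)silyl]oxy}methyl)-6,6,9a-trimethyl-2,5,5a,6,7,8,9,9a-octahydro-1-benzoxepin-2-ol | CC1(C)[C@@H](Br)CC[C@]2(C)OC(O)(CBr)C(CO[Si](C)(C)C(C)(C)C)=CC[C@@H]12
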